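**Retrosynthetic overview**

1. Target 19 comes from silylated flavanone 18 by global desilylation. Ring C of 18 is opened at C2–C3, the bond made last by an enantioselective intramolecular carbene C–H insertion of diazo ketone 17 under chiral dirhodium tetracarboxylate catalysis.
2. Enabling feature: C2 of pyranone ring C is both benzylic to ring B (para-alkoxy-substituted) and bound to the ring oxygen O1, and it lies six atoms from C3 (C3–C4(=O)–C4a–C8a–O1–C2). In the precursor it is therefore a doubly activated O–CH2–aryl methylene in 1,6-relationship to the carbene carbon.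
3. 17 comes from methyl ketone 15 by diazo transfer; 15 comes from ring A phenol 7 and benzylic alcohol 14 by Mitsunobu etherification, which makes the O1–C2 bond.
4. 7 comes from 2,4,6-trihydroxyacetophenone by bis-silylation, O-prenylation and para-Claisen–Cope rearrangement. 14 comes from bromocatechol ester 8 and (E)-β-ocimene by B-alkyl Suzuki coupling, enantioselective Wacker-type cyclisation (dihydropyran ring, quaternary center and diene in one step) and ester reduction.
5. Ring order: rings A and B are bought as arenes; the dihydropyran ring fused to ring B closes in step 6 and pyranone ring C closes in step 10.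

Key step: step 10

Remark: methyl 3-bromo-4,5-dihydroxybenzoate and isomerically enriched (E)-β-ocimene are assumed to be bought as such.
Remark: the sense of induction of the chiral catalysts in steps 6 and 10 cannot be predicted with confidence for these substrates; one ligand enantiomer is named in step 6, and its mirror image is to be used if a model substrate shows the opposite sense. In step 10 the ligand enantiomer that furnishes 18, as judged on a model substrate, is the one used.
Remark: catalyst-bound species (alkylpalladium, rhodium carbene) are described in the Why lines and carry no number; free intermediates formed in the flask are numbered.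

**Route**

Step 1
Reactants: 1 1-(2,4,6-trihydroxyphenyl)ethan-1-one
Product: 2 1-[2,4-bis(tert-butyldimethylsilyloxy)-6-hydroxyphenyl]ethan-1-one
Conditions: TBSCl (2.1 equiv), imidazole (4.5 equiv), DMF, 0 °C to rt
Reagents that add atoms: tert-butyldimethylsilyl chloride, CC(C)(C)[Si](C)(C)Cl
Why: Silylation of phenols with a silyl chloride and imidazole should take the free 4-hydroxyl and one of the two equivalent ortho-hydroxyls, while the last hydroxyl stays free because its hydrogen bond to the acetyl carbonyl makes it the least nucleophilic and most hindered site.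

Step 2
Reactants: 2 1-[2,4-bis(tert-butyldimethylsilyloxy)-6-hydroxyphenyl]ethan-1-one; 3 3-methylbut-2-en-1-ol
Product: 4 1-[2,4-bis(tert-butyldimethylsilyloxy)-6-(3-methylbut-2-en-1-yloxy)phenyl]ethan-1-one
Conditions: PPh3, DIAD, THF, 0 °C to rt
Reagents that add atoms: none
Why: Mitsunobu etherification should alkylate the remaining acidic, chelated phenol at the primary allylic carbon under neutral conditions that leave the aryl silyl ethers untouched.

Step 3
Reactants: 4 1-[2,4-bis(tert-butyldimethylsilyloxy)-6-(3-methylbut-2-en-1-yloxy)phenyl]ethan-1-one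
Product: 7 1-[2,4-bis(tert-butyldimethylsilyloxy)-6-hydroxy-3-(3-methylbut-2-en-1-yl)phenyl]ethan-1-one, via ortho-dienone 5 (not isolated), via para-dienone 6 (not isolated)
Conditions: Eu(fod)3 [tris(6,6,7,7,8,8,8-heptafluoro-2,2-dimethyloctane-3,5-dionato)europium] (10 mol %), toluene, 80 °C
Reagents that add atoms: none
Why: A lanthanide-catalysed aromatic Claisen rearrangement to the ortho position followed by a Cope rearrangement (para-Claisen–Cope) should carry the prenyl group unrearranged to C3, para to the ether oxygen, and rearomatisation frees exactly the hydroxyl that is etherified in step 8, which fixes the 6-prenyl pattern of the flavanone.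

Step 4
Reactants: 8 methyl 3-bromo-4,5-dihydroxybenzoate
Product: 9 methyl 3-bromo-4-hydroxy-5-[(triisopropylsilyl)oxy]benzoate
Conditions: TIPSCl (1.05 equiv), imidazole (2.5 equiv), DMF, 0 °C to rt
Reagents that add atoms: triisopropylsilyl chloride, CC(C)[Si](Cl)(C(C)C)C(C)C
Why: Monosilylation of the catechol should place the bulky silyl group on the less hindered, less acidic 5-hydroxyl, and base-mediated 1,2-silyl migration between the catechol oxygens converges on the same isomer because the 4-phenoxide (para to the ester, ortho to bromine) is the more stable one.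

Step 5
Reactants: 9 methyl 3-bromo-4-hydroxy-5-[(triisopropylsilyl)oxy]benzoate; 10 (3E)-3,7-dimethylocta-1,3,6-triene [(E)-β-ocimene]
Product: 12 methyl 3-[(3E)-3,7-dimethylocta-3,6-dien-1-yl]-4-hydroxy-5-[(triisopropylsilyl)oxy]benzoate, via alkylborane 11 (not isolated)
Conditions: 10, 9-BBN, THF, 0 °C to rt; then 9, PdCl2(dppf) (5 mol %), aq K3PO4, DMF, 50 °C
Reagents that add atoms: none
Why: 9-BBN should hydroborate the monosubstituted terminal alkene of the triene with anti-Markovnikov selectivity far faster than the two trisubstituted alkenes, and the primary B-alkyl borane then undergoes B-alkyl Suzuki–Miyaura coupling with the aryl bromide with the (E)-alkene intact.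

Step 6
Reactants: 12 methyl 3-[(3E)-3,7-dimethylocta-3,6-dien-1-yl]-4-hydroxy-5-[(triisopropylsilyl)oxy]benzoate
Product: 13 methyl (2S)-2-methyl-2-[(1E)-4-methylpenta-1,3-dien-1-yl]-8-[(triisopropylsilyl)oxy]-3,4-dihydro-2H-chromene-6-carboxylate
Conditions: Pd(OCOCF3)2 (10 mol %), (S,S)-Bn-BOXAX (2,2'-bis[(4S)-4-benzyl-4,5-dihydrooxazol-2-yl]-1,1'-binaphthyl, 20 mol %), p-benzoquinone (4 equiv), MeOH, rt
Reagents that add atoms: none
Why: In this enantioselective Wacker-type oxidative cyclisation the palladium phenoxide should add across the proximal trisubstituted alkene in 6-exo fashion, the chiral bis(oxazoline) ligand selecting the alkene face and so setting the quaternary C2 as (S), and β-hydride elimination, possible only toward the allylic CH2 because the other β-carbon is quaternary, gives the conjugated (E)-diene while benzoquinone reoxidises palladium.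

Step 7
Reactants: 13 methyl (2S)-2-methyl-2-[(1E)-4-methylpenta-1,3-dien-1-yl]-8-[(triisopropylsilyl)oxy]-3,4-dihydro-2H-chromene-6-carboxylate
Product: 14 {(2S)-2-methyl-2-[(1E)-4-methylpenta-1,3-dien-1-yl]-8-[(triisopropylsilyl)oxy]-3,4-dihydro-2H-chromen-6-yl}methanol
Conditions: i-Bu2AlH (2.5 equiv), CH2Cl2, −78 °C; aq Rochelle salt
Reagents that add atoms: none
Why: Hydride reduction of the aryl ester with i-Bu2AlH at low temperature should give the benzylic alcohol without touching the diene, the tertiary allylic ether or the aryl silyl ether.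

Step 8
Reactants: 7 1-[2,4-bis(tert-butyldimethylsilyloxy)-6-hydroxy-3-(3-methylbut-2-en-1-yl)phenyl]ethan-1-one; 14 {(2S)-2-methyl-2-[(1E)-4-methylpenta-1,3-dien-1-yl]-8-[(triisopropylsilyl)oxy]-3,4-dihydro-2H-chromen-6-yl}methanol
Product: 15 1-[2,4-bis(tert-butyldimethylsilyloxy)-3-(3-methylbut-2-en-1-yl)-6-({(2S)-2-methyl-2-[(1E)-4-methylpenta-1,3-dien-1-yl]-8-[(triisopropylsilyl)oxy]-3,4-dihydro-2H-chromen-6-yl}methoxy)phenyl]ethan-1-one
Conditions: PPh3, DIAD, THF, 0 °C to rt
Reagents that add atoms: none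
Why: Mitsunobu etherification should join the two halves by SN2 displacement at the primary benzylic carbon by the only free phenol of 7, creating the O1–C2 bond of the future ring C without acid or base.

Step 9
Reactants: 15 1-[2,4-bis(tert-butyldimethylsilyloxy)-3-(3-methylbut-2-en-1-yl)-6-({(2S)-2-methyl-2-[(1E)-4-methylpenta-1,3-dien-1-yl]-8-[(triisopropylsilyl)oxy]-3,4-dihydro-2H-chromen-6-yl}methoxy)phenyl]ethan-1-one
Product: 17 2-diazo-1-[2,4-bis(tert-butyldimethylsilyloxy)-3-(3-methylbut-2-en-1-yl)-6-({(2S)-2-methyl-2-[(1E)-4-methylpenta-1,3-dien-1-yl]-8-[(triisopropylsilyl)oxy]-3,4-dihydro-2H-chromen-6-yl}methoxy)phenyl]ethan-1-one, via trifluoroacetyl diketone 16 (not isolated)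
Conditions: LiN(SiMe3)2, THF, −78 °C; CF3CO2CH2CF3; aq HCl work-up; then MsN3, Et3N, H2O (1 equiv), MeCN, rt
Reagents that add atoms: methanesulfonyl azide, CS(=O)(=O)N=[N+]=[N-]
Why: In this detrifluoroacetylative (Regitz-type) diazo transfer, kinetic enolisation of the methyl ketone and Claisen acylation should give an activated 1,3-diketone whose enolate adds to the sulfonyl azide and fragments with transfer of the trifluoroacetyl group to nitrogen, a sequence that is standard for aryl methyl ketones and tolerates silyl ethers and alkenes.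

Step 10
Reactants: 17 2-diazo-1-[2,4-bis(tert-butyldimethylsilyloxy)-3-(3-methylbut-2-en-1-yl)-6-({(2S)-2-methyl-2-[(1E)-4-methylpenta-1,3-dien-1-yl]-8-[(triisopropylsilyl)oxy]-3,4-dihydro-2H-chromen-6-yl}methoxy)phenyl]ethan-1-one
Product: 18 (2S)-5,7-bis(tert-butyldimethylsilyloxy)-2-{(2S)-2-methyl-2-[(1E)-4-methylpenta-1,3-dien-1-yl]-8-[(triisopropylsilyl)oxy]-3,4-dihydro-2H-chromen-6-yl}-6-(3-methylbut-2-en-1-yl)-2,3-dihydro-4H-chromen-4-one
Conditions: dirhodium tetrakis[N-phthaloyl-tert-leucinate], Rh2(PTTL)4 (2 mol %; ligand enantiomer chosen for the (2S)-flavanone), CH2Cl2, 0 °C, addition of 17 over 3 h, final 0.005 M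
Reagents that add atoms: none
Why: The dirhodium tetracarboxylate should extrude N2 from 17 to give an electrophilic rhodium carbene at C3, which inserts into a C–H bond of the O–CH2–aryl group through a three-centre, hydride-transfer-like transition state, forming the C2–C3 bond and releasing the catalyst. The closest known reaction type is the dirhodium-carboxylate-catalysed intramolecular C–H insertion of 2-alkoxyaryl diazo ketones to chroman-4-ones, for which enantioselective versions with chiral carboxylate ligands exist. Ring C closes as a six-membered ring by 1,6-insertion (C3, C4, C4a, C8a, O1, C2 counted from the carbene carbon) through a chair-like six-membered transition state that contains the ether oxygen. The new stereocenter C2 is set under catalyst control: the chiral carboxylate ligands select one of the two benzylic hydrogens, which are diastereotopic only through the remote chroman center, and insertion occurs with retention, so the ligand enantiomer decides between 2S and 2R. The step needs chemoselectivity for this C–H bond over oxonium-ylide formation with 1,2-benzyl shift, cyclopropanation of the prenyl and dienyl alkenes, and O–H insertion. This is secured by the double activation of the methylene (ether oxygen and electron-rich para-alkoxyaryl group), by the weak donor ability of the ether oxygen, whose lone pair is conjugated with the aryl ketone, by silylation of all three phenols, and by the distance of the alkenes (the prenyl alkene could only close a seven-membered ring), with slow addition at high dilution suppressing bimolecular paths.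

Step 11
Reactants: 18 (2S)-5,7-bis(tert-butyldimethylsilyloxy)-2-{(2S)-2-methyl-2-[(1E)-4-methylpenta-1,3-dien-1-yl]-8-[(triisopropylsilyl)oxy]-3,4-dihydro-2H-chromen-6-yl}-6-(3-methylbut-2-en-1-yl)-2,3-dihydro-4H-chromen-4-one
Product: 19 (2S)-5,7-dihydroxy-2-{(2S)-8-hydroxy-2-methyl-2-[(1E)-4-methylpenta-1,3-dien-1-yl]-3,4-dihydro-2H-chromen-6-yl}-6-(3-methylbut-2-en-1-yl)-2,3-dihydro-4H-chromen-4-one
Conditions: Bu4NF (4 equiv), AcOH (4 equiv), THF, 0 °C to rt
Reagents that add atoms: none
Why: Fluoride should cleave all three aryl silyl ethers, and buffering with acetic acid keeps the medium near neutral so that neither base-induced ring opening of the flavanone (which would scramble C2) nor acid ionisation of the tertiary dienyl ether can occur.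

**Compound list**

1 | 1-(2,4,6-trihydroxyphenyl)ethan-1-one | CC(=O)c1c(O)cc(O)cc1O | starting material
2 | 1-[2,4-bis(tert-butyldimethylsilyloxy)-6-hydroxyphenyl]ethan-1-one | CC(=O)c1c(O)cc(O[Si](C)(C)C(C)(C)C)cc1O[Si](C)(C)C(C)(C)C | intermediate
3 | 3-methylbut-2-en-1-ol | CC(C)=CCO | starting material
4 | 1-[2,4-bis(tert-butyldimethylsilyloxy)-6-(3-methylbut-2-en-1-yloxy)phenyl]ethan-1-one | CC(=O)c1c(OCC=C(C)C)cc(O[Si](C)(C)C(C)(C)C)cc1O[Si](C)(C)C(C)(C)C | intermediate
5 | ortho-dienone: 2-acetyl-3,5-bis(tert-butyldimethylsilyloxy)-6-(2-methylbut-3-en-2-yl)cyclohexa-2,4-dien-1-one | CC(=O)C1=C(O[Si](C)(C)C(C)(C)C)C=C(O[Si](C)(C)C(C)(C)C)C(C(C)(C)C=C)C1=O | intermediate (not isolated)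
6 | para-dienone: 2-acetyl-3,5-bis(tert-butyldimethylsilyloxy)-4-(3-methylbut-2-en-1-yl)cyclohexa-2,5-dien-1-one | CC(=O)C1=C(O[Si](C)(C)C(C)(C)C)C(CC=C(C)C)C(O[Si](C)(C)C(C)(C)C)=CC1=O | intermediate (not isolated)
7 | 1-[2,4-bis(tert-butyldimethylsilyloxy)-6-hydroxy-3-(3-methylbut-2-en-1-yl)phenyl]ethan-1-one | CC(=O)c1c(O)cc(O[Si](C)(C)C(C)(C)C)c(CC=C(C)C)c1O[Si](C)(C)C(C)(C)C | intermediate
8 | methyl 3-bromo-4,5-dihydroxybenzoate | COC(=O)c1cc(O)c(O)c(Br)c1 | starting material
9 | methyl 3-bromo-4-hydroxy-5-[(triisopropylsilyl)oxy]benzoate | COC(=O)c1cc(O[Si](C(C)C)(C(C)C)C(C)C)c(O)c(Br)c1 | intermediate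
10 | (3E)-3,7-dimethylocta-1,3,6-triene | C=C/C(C)=C/CC=C(C)C | starting material
11 | alkylborane: 9-[(3E)-3,7-dimethylocta-3,6-dien-1-yl]-9-borabicyclo[3.3.1]nonane | B1(CC/C(C)=C/CC=C(C)C)C2CCCC1CCC2 | intermediate (not isolated)
12 | methyl 3-[(3E)-3,7-dimethylocta-3,6-dien-1-yl]-4-hydroxy-5-[(triisopropylsilyl)oxy]benzoate | COC(=O)c1cc(O[Si](C(C)C)(C(C)C)C(C)C)c(O)c(CC/C(C)=C/CC=C(C)C)c1 | intermediate
13 | methyl (2S)-2-methyl-2-[(1E)-4-methylpenta-1,3-dien-1-yl]-8-[(triisopropylsilyl)oxy]-3,4-dihydro-2H-chromene-6-carboxylate | CC(C)=C/C=C/[C@]1(C)CCc2cc(C(=O)OC)cc(O[Si](C(C)C)(C(C)C)C(C)C)c2O1 | intermediate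
14 | {(2S)-2-methyl-2-[(1E)-4-methylpenta-1,3-dien-1-yl]-8-[(triisopropylsilyl)oxy]-3,4-dihydro-2H-chromen-6-yl}methanol | CC(C)=C/C=C/[C@]1(C)CCc2cc(CO)cc(O[Si](C(C)C)(C(C)C)C(C)C)c2O1 | intermediate
15 | 1-[2,4-bis(tert-butyldimethylsilyloxy)-3-(3-methylbut-2-en-1-yl)-6-({(2S)-2-methyl-2-[(1E)-4-methylpenta-1,3-dien-1-yl]-8-[(triisopropylsilyl)oxy]-3,4-dihydro-2H-chromen-6-yl}methoxy)phenyl]ethan-1-one | CC(C)=C/C=C/[C@]1(C)CCc2cc(COc3cc(O[Si](C)(C)C(C)(C)C)c(CC=C(C)C)c(O[Si](C)(C)C(C)(C)C)c3C(C)=O)cc(O[Si](C(C)C)(C(C)C)C(C)C)c2O1 | intermediate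
16 | trifluoroacetyl diketone: 4,4,4-trifluoro-1-[aryl of 15]butane-1,3-dione | CC(C)=C/C=C/[C@]1(C)CCc2cc(COc3cc(O[Si](C)(C)C(C)(C)C)c(CC=C(C)C)c(O[Si](C)(C)C(C)(C)C)c3C(=O)CC(=O)C(F)(F)F)cc(O[Si](C(C)C)(C(C)C)C(C)C)c2O1 | intermediate (not isolated)
17 | 2-diazo-1-[aryl of 15]ethan-1-one (full name in step 9) | CC(C)=C/C=C/[C@]1(C)CCc2cc(COc3cc(O[Si](C)(C)C(C)(C)C)c(CC=C(C)C)c(O[Si](C)(C)C(C)(C)C)c3C(=O)C=[N+]=[N-])cc(O[Si](C(C)C)(C(C)C)C(C)C)c2O1 | intermediate
18 | (2S)-5,7-bis(tert-butyldimethylsilyloxy)-2-{(2S)-2-methyl-2-[(1E)-4-methylpenta-1,3-dien-1-yl]-8-[(triisopropylsilyl)oxy]-3,4-dihydro-2H-chromen-6-yl}-6-(3-methylbut-2-en-1-yl)-2,3-dihydro-4H-chromen-4-one | CC(C)=C/C=C/[C@]1(C)CCc2cc([C@@H]3CC(=O)c4c(cc(O[Si](C)(C)C(C)(C)C)c(CC=C(C)C)c4O[Si](C)(C)C(C)(C)C)O3)cc(O[Si](C(C)C)(C(C)C)C(C)C)c2O1 | intermediate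
19 | (2S)-5,7-dihydroxy-2-{(2S)-8-hydroxy-2-methyl-2-[(1E)-4-methylpenta-1,3-dien-1-yl]-3,4-dihydro-2H-chromen-6-yl}-6-(3-methylbut-2-en-1-yl)-2,3-dihydro-4H-chromen-4-one | CC(C)=C/C=C/[C@]1(C)CCc2cc([C@@H]3CC(=O)c4c(cc(O)c(CC=C(C)C)c4O)O3)cc(O)c2O1 | target

**Step count and risks**

Total step count: 11. Longest linear sequence: 8 steps (steps 4 to 11, from 8).

Steps most likely to fail:

1. Step 10. The carbene may be diverted into oxonium-ylide formation at the ether oxygen followed by a 1,2-benzyl (Stevens) shift, or into alkene cyclopropanation, and the catalyst may discriminate the two benzylic hydrogens poorly. The fallback builds ring C the classical way; it sets out from 14 and 7 and comes back at 18.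
   - Alcohol 14 is oxidised with MnO2 (CH2Cl2, rt) to (2S)-2-methyl-2-[(1E)-4-methylpenta-1,3-dien-1-yl]-8-[(triisopropylsilyl)oxy]-3,4-dihydro-2H-chromene-6-carbaldehyde F1.
   - Claisen–Schmidt condensation of F1 with 7 (pyrrolidine, toluene, molecular sieves, rt to 50 °C) should give (2E)-1-[2,4-bis(tert-butyldimethylsilyloxy)-6-hydroxy-3-(3-methylbut-2-en-1-yl)phenyl]-3-{(2S)-2-methyl-2-[(1E)-4-methylpenta-1,3-dien-1-yl]-8-[(triisopropylsilyl)oxy]-3,4-dihydro-2H-chromen-6-yl}prop-2-en-1-one F2.
   - In F2 only the free 6-hydroxyl can add to the enone, so oxa-Michael closure under the same amine conditions should give 18 as a mixture of C2 epimers, to be separated by preparative HPLC on a chiral stationary phase.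

2. Step 6. The product diene may be over-oxidised or isomerised by divalent palladium and benzoquinone, and face selectivity may be lost if the alkene geometry of 10 is not uniform. The fallback forms the ring on the directly precedented substrate and builds the diene afterwards; it sets out from 9 and comes back at 13.
   - (3E)-3-Methylpenta-1,3-diene is hydroborated with 9-BBN to 9-[(3E)-3-methylpent-3-en-1-yl]-9-borabicyclo[3.3.1]nonane F3.
   - F3 is coupled with 9 under the conditions of step 5 to methyl 4-hydroxy-3-[(3E)-3-methylpent-3-en-1-yl]-5-[(triisopropylsilyl)oxy]benzoate F4.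
   - Oxidative cyclisation of F4 under the conditions of step 6 ends in a plain vinyl group and should give methyl (2S)-2-ethenyl-2-methyl-8-[(triisopropylsilyl)oxy]-3,4-dihydro-2H-chromene-6-carboxylate F5, so no diene is present while palladium and benzoquinone are.
   - Lemieux–Johnson cleavage of the vinyl group (OsO4 cat., NaIO4, 2,6-lutidine, dioxane/H2O) gives methyl (2S)-2-formyl-2-methyl-8-[(triisopropylsilyl)oxy]-3,4-dihydro-2H-chromene-6-carboxylate F6.
   - Horner–Wadsworth–Emmons olefination of F6 with lithiated diethyl (3-methylbut-2-en-1-yl)phosphonate (n-BuLi, THF, −78 °C to rt) should give the (E)-diene 13.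

3. Step 3. The ortho-dienone may tautomerise before the Cope shift and give the ortho (1,1-dimethylallyl) product, because the para position is shielded by two silyloxy groups. The fallback installs the prenyl group first and relies on sterics in the etherification; it sets out from 1 and comes back at 15.
   - C-Prenylation of 1 with prenyl bromide and DBU in THF gives 1-[2,4,6-trihydroxy-3-(3-methylbut-2-en-1-yl)phenyl]ethan-1-one F7 as one regioisomer, since the two free ring positions of 1 are equivalent.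
   - One equivalent of TBSCl with imidazole should silylate the non-chelated, most acidic 4-hydroxyl and give 1-[4-(tert-butyldimethylsilyloxy)-2,6-dihydroxy-3-(3-methylbut-2-en-1-yl)phenyl]ethan-1-one F8.
   - Mitsunobu etherification of F8 with 14 (PPh3, DIAD, THF) is expected at the less hindered ortho-hydroxyl, the one not flanked by the prenyl group, giving 1-[4-(tert-butyldimethylsilyloxy)-2-hydroxy-3-(3-methylbut-2-en-1-yl)-6-({(2S)-2-methyl-2-[(1E)-4-methylpenta-1,3-dien-1-yl]-8-[(triisopropylsilyl)oxy]-3,4-dihydro-2H-chromen-6-yl}methoxy)phenyl]ethan-1-one F9.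
   - Silylation of the remaining chelated hydroxyl of F9 with TBSOTf and 2,6-lutidine (CH2Cl2, 0 °C) gives 15.

Further compounds

F1 | step 10 | (2S)-2-methyl-2-[(1E)-4-methylpenta-1,3-dien-1-yl]-8-[(triisopropylsilyl)oxy]-3,4-dihydro-2H-chromene-6-carbaldehyde | CC(C)=C/C=C/[C@]1(C)CCc2cc(C=O)cc(O[Si](C(C)C)(C(C)C)C(C)C)c2O1
F2 | step 10 | (2E)-1-[2,4-bis(tert-butyldimethylsilyloxy)-6-hydroxy-3-(3-methylbut-2-en-1-yl)phenyl]-3-{(2S)-2-methyl-2-[(1E)-4-methylpenta-1,3-dien-1-yl]-8-[(triisopropylsilyl)oxy]-3,4-dihydro-2H-chromen-6-yl}prop-2-en-1-one | CC(C)=C/C=C/[C@]1(C)CCc2cc(/C=C/C(=O)c3c(O)cc(O[Si](C)(C)C(C)(C)C)c(CC=C(C)C)c3O[Si](C)(C)C(C)(C)C)cc(O[Si](C(C)C)(C(C)C)C(C)C)c2O1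
F3 | step 6 | 9-[(3E)-3-methylpent-3-en-1-yl]-9-borabicyclo[3.3.1]nonane | B1(CC/C(C)=C/C)C2CCCC1CCC2
F4 | step 6 | methyl 4-hydroxy-3-[(3E)-3-methylpent-3-en-1-yl]-5-[(triisopropylsilyl)oxy]benzoate | COC(=O)c1cc(O[Si](C(C)C)(C(C)C)C(C)C)c(O)c(CC/C(C)=C/C)c1
F5 | step 6 | methyl (2S)-2-ethenyl-2-methyl-8-[(triisopropylsilyl)oxy]-3,4-dihydro-2H-chromene-6-carboxylate | C=C[C@]1(C)CCc2cc(C(=O)OC)cc(O[Si](C(C)C)(C(C)C)C(C)C)c2O1
F6 | step 6 | methyl (2S)-2-formyl-2-methyl-8-[(triisopropylsilyl)oxy]-3,4-dihydro-2H-chromene-6-carboxylate | O=C[C@]1(C)CCc2cc(C(=O)OC)cc(O[Si](C(C)C)(C(C)C)C(C)C)c2O1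
F7 | step 3 | 1-[2,4,6-trihydroxy-3-(3-methylbut-2-en-1-yl)phenyl]ethan-1-one | CC(=O)c1c(O)cc(O)c(CC=C(C)C)c1O
F8 | step 3 | 1-[4-(tert-butyldimethylsilyloxy)-2,6-dihydroxy-3-(3-methylbut-2-en-1-yl)phenyl]ethan-1-one | CC(=O)c1c(O)cc(O[Si](C)(C)C(C)(C)C)c(CC=C(C)C)c1O
F9 | step 3 | 1-[4-(tert-butyldimethylsilyloxy)-2-hydroxy-3-(3-methylbut-2-en-1-yl)-6-({(2S)-2-methyl-2-[(1E)-4-methylpenta-1,3-dien-1-yl]-8-[(triisopropylsilyl)oxy]-3,4-dihydro-2H-chromen-6-yl}methoxy)phenyl]ethan-1-one | CC(C)=C/C=C/[C@]1(C)CCc2cc(COc3cc(O[Si](C)(C)C(C)(C)C)c(CC=C(C)C)c(O)c3C(C)=O)cc(O[Si](C(C)C)(C(C)C)C(C)C)c2O1
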